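- The blue run, charged like the new flasks, holds 28% of its substrate and 75% of target at 1.00 h, so the two add up to the charge within the scatter, and substrate lost can be read as target made.

| flask | substrate | capture agent | free catalyst | remark | time |
|---|---|---|---|---|---|
| blue | 20 mM | 6 mM | 1 mM | run made earlier |  |
| ochre | 20 mM | 3 mM | 1 mM | run made earlier |  |
| amber | 20 mM | 12 mM | 1 mM | run made earlier |  |
| Saturday's | 20 mM | 6.00 mM | 1.0 mM | a single well-mixed tank run continuously and read at steady state, 4.0 h in it on average |  |
| Friday's | 20 mM | 6.00 mM | 1.0 mM | a closed flask charged with all of it at once and left for 4.0 h | 4.0 h |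
| Thursday's | 20 mM (fed, over 4.00 h) | 6.00 mM | 1.0 mM | a stirred flask in which substrate is dosed at a steady rate over 4.00 h without added volume, worked up at 4.0 h | 4.0 h |

| run | time / h | target / % | substrate / % |
|---|---|---|---|
| blue | 0.200 | 20 | 79 |
| blue | 0.667 | 53 | 44 |
| blue | 1.00 | 75 | 28 |
| blue | 1.50 | 86 | 17 |
| blue | 2.50 | 98 | 3 |
| blue | 3.00 | 99 | 1 |
| blue | 4.00 | 98 | 1 |
| ochre | 0.333 | 36 | 63 |
| ochre | 0.500 | 48 | 53 |
| ochre | 0.667 | 60 | 39 |
| ochre | 1.00 | 72 | 25 |
| ochre | 1.50 | 93 | 10 |
| ochre | 2.50 | 95 | 1 |
| ochre | 4.00 | 100 | 0 |
| amber | 0.200 | 25 | 75 |
| amber | 0.667 | 53 | 44 |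
| amber | 1.00 | 67 | 30 |
| amber | 1.50 | 80 | 17 |
| amber | 2.50 | 93 | 5 |
| amber | 3.00 | 99 | 4 |
| amber | 4.00 | 96 | 0 |

(each reading ± 2 percentage points)

- the stated concentrations are those of everything mixed, before any reaction; amounts are the same in each set-up
- the earlier runs were read with a standard deviation of 2 percentage points
- what may be going on: substrate + free catalyst <-> catalyst intermediate A; catalyst intermediate A -> catalyst intermediate B; catalyst intermediate B -> free catalyst + target; capture agent + catalyst intermediate B -> trapped intermediate
- the feed brings no volume worth counting
- the earlier runs were made in a closed, stirred flask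

1. the set-up with the highest amount of target at the outlet or at the end, in percent of the substrate put in ("none" if the first two lie within 2 percentage points) (Saturday's / Friday's / Thursday's / none)
2. amount of target at the outlet or at the end, in percent of the substrate put in, Saturday's
3. amount of target at the outlet or at the end, in percent of the substrate put in, Friday's
4. amount of target at the outlet or at the end, in percent of the substrate put in, Thursday's

- Read as pseudo-first-order decay, with free catalyst taken as constant, that blue reading gives 1.27 h⁻¹, so a substrate lifetime, the time to fall to a fraction 1/e, is 0.786 h.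
- Into 4.0 h go 5.09 lifetimes.
- Friday's closed flask gives every portion the full time, so substrate left is exp(-n) and target is 99.4%.
- Saturday's tank holds its contents at the outlet level, so substrate left is 1/(1+n) and target is 83.6%.
- Thursday's feed gives a portion the time remaining after its entry, so substrate left averages (1-exp(-n))/n and target is 80.5%.
- The weak link is one reading with a scatter of 2 percentage points. The blue, ochre and amber readings at 1.00 h are 28%, 25% and 30%, with capture agent at 6 mM, 3 mM and 12 mM; taking their spread as scatter, their mean gives 1.28 h⁻¹.
- The lifetime count, the time in the vessel divided by the substrate lifetime, becomes 5.14, which moves Saturday's target to 83.7%. Thursday's becomes 80.7% and Friday's 99.4%, so Friday's stands above both.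
- The forecast, lower than this reckoning for Saturday's and Friday's, gives 82%, 98% and 80% for Saturday's, Friday's and Thursday's, with Friday's best: “Friday's wins clearly”.
- The flasks give 84.4% for Saturday's, 98.6% for Friday's and 82.5% for Thursday's, so Friday's is highest.

    substrate + free catalyst ⇌ catalyst intermediate A (K = 33.0 M⁻¹, k = 2.20 M⁻¹ s⁻¹)
    catalyst intermediate A → catalyst intermediate B (k = 0.0220 s⁻¹)
    catalyst intermediate B → free catalyst + target (k = 0.110 s⁻¹)
    capture agent + catalyst intermediate B → trapped intermediate (k = 0.200 M⁻¹ s⁻¹)

- While the feed ran in Thursday's flask, substrate stood at 14.0% of the charge and target at 35.3% at 2.00 h, and capture of catalyst intermediate B had already put 7.64% of the catalyst into trapped intermediate. At 4.00 h Thursday's flask held 82.5% of target, 17.7% of the catalyst as trapped intermediate and 16.3% of substrate, below the 19.3% that the count of 5.14 leaves. Scaling the count with free catalyst gives 1.28 for a neighbour of Thursday's charged with 0.25 mM, so the dosing rule leaves 56.4% of substrate, and at 4.00 h that neighbour holds 57.8% of its substrate charge as substrate.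

The runs are simulated from invented constants; the scatter is artificial.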